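**Plan**

1. Ring numbering: C1 (CHO), C2 (2-acetoxytridecyl), C3 (OH), C4 (OMe), C5 (H), C6 (OH); this benzene ring is the only ring.
2. Retrosynthesis: the C1–CHO bond and the O-protecting groups are removed first, then the ring is cut at C6–C5, C4–C3 and C3–C2.
3. Enabling feature: the para oxygenated carbons C3 and C6 are the phenol and alkoxy carbons of a chromium-carbene benzannulation; C4(OMe)–C5(H) is methoxyacetylene, C3 is a CO ligand, and C6–C1–C2 is an alkenyl(methoxy)carbene carrying the side chain on C2.
4. The carbene complex goes back to an (E)-alkenyl iodide and Cr(CO)6, the iodide to a homopropargylic alcohol, and that to acetylide plus (R)-2-undecyloxirane, made from decylmagnesium bromide and (R)-epichlorohydrin.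
5. Forward: the chain is joined C10 + C3 + C2, the carbene complex is made, the benzene ring closes in one step, then O-benzylation, silyl-to-acetyl exchange, formylation at C1 and a final BCl3 unmasking of C3–OH and C6–OH.
6. Stereochemistry: the single (R) centre is the carbinol carbon of (R)-epichlorohydrin; its C–O bond is never broken.

Key step: step 8

Assumption: methoxyacetylene is too volatile to be bought reliably, so it is prepared (step 1) and used as a cold THF solution.
Note on SMILES: π-bound cyclopentadienyl ligands are drawn σ-bonded, and π-bound Cr(CO)3 is drawn as a separate fragment.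

**Step 1**
Reactants: 1 chloroacetaldehyde dimethyl acetal (2-chloro-1,1-dimethoxyethane)
Product: 3 methoxyacetylene (methoxyethyne), via sodium methoxyacetylide 2 (not isolated)
Conditions: NaNH2 (3 equiv), liq. NH3, −33 °C; NH3 evaporated; sat. aq. NaCl, −70 °C → rt; distilled into a −78 °C trap, stored as a cold THF solution
Reagents that add atoms: none
Why: Amide base should effect two successive eliminations (methanol, then HCl) from the α-chloroacetal, the standard dehydrohalogenation route to 1-alkoxyalkynes, and the product is held as acetylide 2 until the cold aqueous quench.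

**Step 2**
Reactants: 4 1-bromodecane; 5 (R)-epichlorohydrin
Product: 7 (2R)-1-chlorotridecan-2-ol, via decylmagnesium bromide 6 (not isolated)
Conditions: Mg, THF, rt → 40 °C; then 5, CuI (10 mol %), THF, −40 → −20 °C; then 1 M HCl
Reagents that add atoms: none
Why: Copper-catalysed Grignard opening of the epoxide (SN2 at the unsubstituted ring carbon) should outpace attack at the chloromethyl group, and because the carbinol C–O bond is not touched the (R) configuration of 5 is carried into 7.

**Step 3**
Reactants: 7 (2R)-1-chlorotridecan-2-ol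
Product: 8 (2R)-2-undecyloxirane [(R)-1,2-epoxytridecane]
Conditions: NaOH (powdered), Et2O, rt
Reagents that add atoms: none
Why: Intramolecular Williamson etherification (the alkoxide displaces chloride at the primary carbon) should close the oxirane without involving the stereocentre.

**Step 4**
Reactants: 8 (2R)-2-undecyloxirane
Product: 9 (4R)-pentadec-1-yn-4-ol
Conditions: LiC≡CH·H2NCH2CH2NH2 (1.5 equiv), DMSO, rt; then H2O
Reagents that add atoms: lithium acetylide–ethylenediamine complex, LiC≡CH·H2NCH2CH2NH2, [Li]C#C.NCCN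
Why: SN2 opening of a terminal epoxide by lithium acetylide in DMSO should occur only at the CH2 terminus, giving the homopropargylic alcohol with the carbinol centre unchanged.

**Step 5**
Reactants: 9 (4R)-pentadec-1-yn-4-ol
Product: 10 tert-butyldimethyl{[(4R)-pentadec-1-yn-4-yl]oxy}silane
Conditions: TBSCl, imidazole, DMF, rt
Reagents that add atoms: tert-butyldimethylsilyl chloride, CC(C)(C)[Si](C)(C)Cl
Why: Corey silylation (TBSCl–imidazole in DMF) should protect the secondary alcohol as an ether that tolerates Cp2Zr(H)Cl, t-BuLi and the carbene chemistry ahead.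

**Step 6**
Reactants: 10 tert-butyldimethyl{[(4R)-pentadec-1-yn-4-yl]oxy}silane
Product: 12 tert-butyl{[(1E,4R)-1-iodopentadec-1-en-4-yl]oxy}dimethylsilane, via alkenylzirconocene chloride 11 (not isolated)
Conditions: Cp2Zr(H)Cl (1.5 equiv), THF, rt, dark; then I2, THF, 0 °C
Reagents that add atoms: iodine, II
Why: Schwartz hydrozirconation adds Zr–H syn across the terminal alkyne with zirconium on the terminal carbon, and iodinolysis of the C–Zr bond with retention should give the (E)-alkenyl iodide.

**Step 7**
Reactants: 12 tert-butyl{[(1E,4R)-1-iodopentadec-1-en-4-yl]oxy}dimethylsilane; 13 chromium hexacarbonyl, Cr(CO)6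
Product: 16 pentacarbonyl[(2E,5R)-5-(tert-butyldimethylsilyloxy)-1-methoxyhexadec-2-en-1-ylidene]chromium, via alkenyllithium 14 (not isolated), via lithium acylchromate 15 (not isolated)
Conditions: t-BuLi (2.1 equiv), Et2O, −78 °C; then Cr(CO)6, Et2O, −78 °C → rt; solvent exchange; MeOTf, CH2Cl2, 0 °C
Reagents that add atoms: methyl trifluoromethanesulfonate, COS(=O)(=O)C(F)(F)F
Why: Fischer carbene synthesis: iodine–lithium exchange with retention of alkene geometry, addition of the alkenyllithium to a CO ligand of Cr(CO)6 and O-methylation of the resulting acylate with a hard methylating agent should give the alkenyl(methoxy)carbene complex.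

**Step 8**
Reactants: 16 pentacarbonyl[(2E,5R)-5-(tert-butyldimethylsilyloxy)-1-methoxyhexadec-2-en-1-ylidene]chromium; 3 methoxyacetylene
Product: 20 2-[(2R)-2-(tert-butyldimethylsilyloxy)tridecyl]-4,6-dimethoxyphenol, via dienylcarbene complex 17 (not isolated), via chromium-bound dienylketene 18 (not isolated), via phenol tricarbonylchromium complex 19 (not isolated)
Conditions: 3 (3 equiv), THF (0.05 M), 50 °C, sealed tube; then CO (1 atm), hν (Pyrex), rt; then air, hν, Et2O, rt
Reagents that add atoms: none
Why: Proposed new method: on warming, 16 loses one CO and the alkyne inserts into the chromium–carbene bond, the nucleophilic unsubstituted carbon of the ynol ether bonding to the electrophilic carbene carbon (C6–C5) to give dienylcarbene 17; migration of a CO ligand onto the new carbene carbon (C4–C3) gives dienylketene 18, and its six-electron electrocyclization onto the alkene terminus (C3–C2) followed by enolization gives arene complex 19, from which air and light release 20. The closest known reactions are the Dötz benzannulation of alkenyl(alkoxy)carbene complexes of zerovalent chromium with terminal alkynes and the photochemical benzannulation of dienyl(alkoxy)carbene chromium complexes to ortho-alkoxyphenols; a 1-alkoxyalkyne has not been established as the alkyne partner, which is why the step is a proposal. Because 17 is a heteroatom-stabilized carbene that could resist thermal CO migration, as the aminocarbenes from ynamine insertion do, the mixture is irradiated under CO after the thermal stage so that any 17 left is carbonylated photochemically to 18. The one ring formed, the benzene ring, closes by 6π electrocyclization of 18; no stereocentre is created, and the silyloxy-bearing carbon is separated from C2 by a methylene group and takes no part. The step needs the insertion regiochemistry that puts the methoxy-bearing alkyne carbon beside the CO-derived carbon, and both the larger size of OMe against H and the polarization of the ynol ether point that way; the (2E) geometry of 17 required for closure is within reach because its donor–acceptor-substituted C5=C6 bond should rotate easily.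

**Step 9**
Reactants: 20 2-[(2R)-2-(tert-butyldimethylsilyloxy)tridecyl]-4,6-dimethoxyphenol
Product: 21 {[(2R)-1-(2-benzyloxy-3,5-dimethoxyphenyl)tridecan-2-yl]oxy}(tert-butyl)dimethylsilane
Conditions: BnBr, K2CO3, DMF, rt, Ar
Reagents that add atoms: benzyl bromide, BrCc1ccccc1
Why: Williamson O-benzylation of the phenoxide should mask C3–OH with a group that survives fluoride, acylation and Vilsmeier conditions and is removed by BCl3 in the last step.

**Step 10**
Reactants: 21 {[(2R)-1-(2-benzyloxy-3,5-dimethoxyphenyl)tridecan-2-yl]oxy}(tert-butyl)dimethylsilane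
Product: 22 (2R)-1-(2-benzyloxy-3,5-dimethoxyphenyl)tridecan-2-ol
Conditions: Bu4NF, THF, rt; then H2O
Reagents that add atoms: none
Why: Fluoride-induced desilylation should free the secondary alcohol without touching the aryl ethers.

**Step 11**
Reactants: 22 (2R)-1-(2-benzyloxy-3,5-dimethoxyphenyl)tridecan-2-ol
Product: 23 (2R)-1-(2-benzyloxy-3,5-dimethoxyphenyl)tridecan-2-yl acetate
Conditions: Ac2O, pyridine, DMAP (cat.), CH2Cl2, rt
Reagents that add atoms: acetic anhydride, CC(=O)OC(C)=O
Why: DMAP-catalysed acetylation of the only free hydroxyl group should install the acetate of the target with retention, since only the O–H bond reacts.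

**Step 12**
Reactants: 23 (2R)-1-(2-benzyloxy-3,5-dimethoxyphenyl)tridecan-2-yl acetate
Product: 25 (2R)-1-(2-benzyloxy-6-formyl-3,5-dimethoxyphenyl)tridecan-2-yl acetate, via aryl iminium chloride 24 (not isolated)
Conditions: POCl3 (1.5 equiv), DMF, 0 → 60 °C; then H2O, 0 °C → rt
Reagents that add atoms: N,N-dimethylformamide, CN(C)C=O; water, O
Why: Vilsmeier–Haack formylation should occur at C1, which is para to the C4 methoxy and ortho to the C6 methoxy group as in the known formylation of 5-alkylresorcinol dimethyl ethers, while C5 between two methoxy groups is shielded; the acetate prevents lactol formation with the new aldehyde.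

**Step 13**
Reactants: 25 (2R)-1-(2-benzyloxy-6-formyl-3,5-dimethoxyphenyl)tridecan-2-yl acetate
Product: 26 (2R)-1-(2-formyl-3,6-dihydroxy-5-methoxyphenyl)tridecan-2-yl acetate (CNP0112378.1)
Conditions: BCl3 (4 equiv), C6HMe5 (3 equiv), CH2Cl2, −78 → 0 °C; then H2O
Reagents that add atoms: none
Why: BCl3 is known to cleave aryl benzyl ethers at low temperature (pentamethylbenzene trapping the benzyl cation) and to remove selectively a methyl ether ortho to a carbonyl group through a six-membered boron chelate, so C3–OH and C6–OH should be freed while the C4 methyl ether, para to the aldehyde, and the acetate remain.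

**Compound list**

1 | chloroacetaldehyde dimethyl acetal (2-chloro-1,1-dimethoxyethane) | ClCC(OC)OC | starting material
2 | sodium methoxyacetylide | [Na+].[C-]#COC | intermediate (not isolated)
3 | methoxyacetylene (methoxyethyne) | C#COC | intermediate
4 | 1-bromodecane | CCCCCCCCCCBr | starting material
5 | (R)-epichlorohydrin [(2R)-2-(chloromethyl)oxirane] | ClC[C@H]1CO1 | starting material
6 | decylmagnesium bromide | CCCCCCCCCC[Mg]Br | intermediate (not isolated)
7 | (2R)-1-chlorotridecan-2-ol | CCCCCCCCCCC[C@@H](O)CCl | intermediate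
8 | (2R)-2-undecyloxirane [(R)-1,2-epoxytridecane] | CCCCCCCCCCC[C@@H]1CO1 | intermediate
9 | (4R)-pentadec-1-yn-4-ol | CCCCCCCCCCC[C@@H](O)CC#C | intermediate
10 | tert-butyldimethyl{[(4R)-pentadec-1-yn-4-yl]oxy}silane | CCCCCCCCCCC[C@H](CC#C)O[Si](C)(C)C(C)(C)C | intermediate
11 | chlorobis(cyclopentadienyl)[(1E,4R)-4-(tert-butyldimethylsilyloxy)pentadec-1-en-1-yl]zirconium | CCCCCCCCCCC[C@H](C/C=C/[Zr](Cl)(C1C=CC=C1)C1C=CC=C1)O[Si](C)(C)C(C)(C)C | intermediate (not isolated)
12 | tert-butyl{[(1E,4R)-1-iodopentadec-1-en-4-yl]oxy}dimethylsilane | CCCCCCCCCCC[C@H](C/C=C/I)O[Si](C)(C)C(C)(C)C | intermediate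
13 | chromium hexacarbonyl, Cr(CO)6 | [Cr].[C-]#[O+].[C-]#[O+].[C-]#[O+].[C-]#[O+].[C-]#[O+].[C-]#[O+] | starting material
14 | [(1E,4R)-4-(tert-butyldimethylsilyloxy)pentadec-1-en-1-yl]lithium | CCCCCCCCCCC[C@H](C/C=C/[Li])O[Si](C)(C)C(C)(C)C | intermediate (not isolated)
15 | lithium pentacarbonyl[(2E,5R)-5-(tert-butyldimethylsilyloxy)-1-oxidohexadec-2-en-1-ylidene]chromate | [Li+].CCCCCCCCCCC[C@H](C/C=C/C([O-])=[Cr](=C=O)(=C=O)(=C=O)(=C=O)=C=O)O[Si](C)(C)C(C)(C)C | intermediate (not isolated)
16 | pentacarbonyl[(2E,5R)-5-(tert-butyldimethylsilyloxy)-1-methoxyhexadec-2-en-1-ylidene]chromium | CCCCCCCCCCC[C@H](C/C=C/C(OC)=[Cr](=C=O)(=C=O)(=C=O)(=C=O)=C=O)O[Si](C)(C)C(C)(C)C | intermediate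
17 | tetracarbonyl[(2E,4E,7R)-7-(tert-butyldimethylsilyloxy)-1,3-dimethoxyoctadeca-2,4-dien-1-ylidene]chromium | CCCCCCCCCCC[C@H](C/C=C/C(OC)=C\C(OC)=[Cr](=C=O)(=C=O)(=C=O)=C=O)O[Si](C)(C)C(C)(C)C | intermediate (not isolated)
18 | (3E,5E,8R)-8-(tert-butyldimethylsilyloxy)-2,4-dimethoxynonadeca-1,3,5-trien-1-one, π-bound to Cr(CO)3 | CCCCCCCCCCC[C@H](C/C=C/C(OC)=C\C(OC)=C=O)O[Si](C)(C)C(C)(C)C.O=C=[Cr](=C=O)=C=O | intermediate (not isolated)
19 | tricarbonyl{η6-2-[(2R)-2-(tert-butyldimethylsilyloxy)tridecyl]-4,6-dimethoxyphenol}chromium | CCCCCCCCCCC[C@H](Cc1cc(OC)cc(OC)c1O)O[Si](C)(C)C(C)(C)C.O=C=[Cr](=C=O)=C=O | intermediate (not isolated)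
20 | 2-[(2R)-2-(tert-butyldimethylsilyloxy)tridecyl]-4,6-dimethoxyphenol | CCCCCCCCCCC[C@H](Cc1cc(OC)cc(OC)c1O)O[Si](C)(C)C(C)(C)C | intermediate
21 | {[(2R)-1-(2-benzyloxy-3,5-dimethoxyphenyl)tridecan-2-yl]oxy}(tert-butyl)dimethylsilane | CCCCCCCCCCC[C@H](Cc1cc(OC)cc(OC)c1OCc1ccccc1)O[Si](C)(C)C(C)(C)C | intermediate
22 | (2R)-1-(2-benzyloxy-3,5-dimethoxyphenyl)tridecan-2-ol | CCCCCCCCCCC[C@@H](O)Cc1cc(OC)cc(OC)c1OCc1ccccc1 | intermediate
23 | (2R)-1-(2-benzyloxy-3,5-dimethoxyphenyl)tridecan-2-yl acetate | CCCCCCCCCCC[C@H](Cc1cc(OC)cc(OC)c1OCc1ccccc1)OC(C)=O | intermediate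
24 | N-{[2-((2R)-2-acetoxytridecyl)-3-benzyloxy-4,6-dimethoxyphenyl]methylidene}-N-methylmethanaminium chloride | CCCCCCCCCCC[C@H](Cc1c(C=[N+](C)C)c(OC)cc(OC)c1OCc1ccccc1)OC(C)=O.[Cl-] | intermediate (not isolated)
25 | (2R)-1-(2-benzyloxy-6-formyl-3,5-dimethoxyphenyl)tridecan-2-yl acetate | CCCCCCCCCCC[C@H](Cc1c(C=O)c(OC)cc(OC)c1OCc1ccccc1)OC(C)=O | intermediate
26 | (2R)-1-(2-formyl-3,6-dihydroxy-5-methoxyphenyl)tridecan-2-yl acetate (CNP0112378.1) | CCCCCCCCCCC[C@H](Cc1c(O)c(OC)cc(O)c1C=O)OC(C)=O | target

**Totals**

Total step count: 13 (step 1 for the alkyne, steps 2–7 for the carbene complex, step 8 for the ring, steps 9–13 for the endgame).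
Longest linear sequence: 12 steps (steps 2–13, from 4 and 5 to 26).

**Steps most likely to fail**

Step 8 (the step carrying the proposal label). The insertion may stop at the heteroatom-stabilized carbene stage without CO migration. The ynol ether may instead add in a [2+2] sense across the electron-poor alkene of 16, or oligomerize at chromium. Fallback, all known chemistry, with the ring taken from a preformed benzene: oxirane 8 would be opened at its terminal carbon with commercial 3,5-dimethoxyphenylmagnesium chloride and CuI (cat.) in THF at −30 °C to give (2R)-1-(3,5-dimethoxyphenyl)tridecan-2-ol F1. Silylation (TBSCl, imidazole, DMF) would give tert-butyl{[(2R)-1-(3,5-dimethoxyphenyl)tridecan-2-yl]oxy}dimethylsilane F2. NBS in MeCN at 0 °C should brominate the ring carbon ortho to the chain and para to a methoxy group, giving {[(2R)-1-(2-bromo-3,5-dimethoxyphenyl)tridecan-2-yl]oxy}(tert-butyl)dimethylsilane F3. Miyaura borylation (B2pin2, PdCl2(dppf), KOAc, dioxane, 80 °C) would give 2-{2-[(2R)-2-(tert-butyldimethylsilyloxy)tridecyl]-4,6-dimethoxyphenyl}-4,4,5,5-tetramethyl-1,3,2-dioxaborolane F4. Oxidation with NaBO3·4H2O in THF–H2O would then give phenol 20, where the route is rejoined at step 9.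

Step 13. Ether cleavage may extend to the C4 methyl ether once a boron-bound oxygen sits beside it at C3, and the HCl formed may cause loss or migration of the acetyl group. Fallback, with the two unmaskings separated and no boron halide: from 25, MgI2·OEt2 in toluene–Et2O at 60 °C should remove only the methyl group ortho to the formyl group, through a six-membered chelate of divalent magnesium, while C3 is still benzylated. This gives (2R)-1-(2-benzyloxy-6-formyl-5-hydroxy-3-methoxyphenyl)tridecan-2-yl acetate F8. Hydrogenolysis (H2, 1 atm, Pd/C, EtOAc, rt) of the benzyl ether under neutral conditions would then give 26.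

Step 12. The bulky chloroiminium electrophile may react sluggishly at the flanked C1 or attack C5 between the two methoxy groups. Fallback, by halogenation, cross-coupling and oxidative cleavage in place of direct formylation: from 23, NBS in MeCN at 0 °C should give (2R)-1-(2-benzyloxy-6-bromo-3,5-dimethoxyphenyl)tridecan-2-yl acetate F5, the small electrophile entering para to the C4 methoxy group. Stille coupling with tributyl(vinyl)stannane (Pd(PPh3)4, toluene, 100 °C) would give (2R)-1-(2-benzyloxy-6-ethenyl-3,5-dimethoxyphenyl)tridecan-2-yl acetate F6. Lemieux–Johnson cleavage (OsO4 cat., NaIO4, 2,6-lutidine, dioxane–H2O) would pass through (2R)-1-[2-benzyloxy-6-(1,2-dihydroxyethyl)-3,5-dimethoxyphenyl]tridecan-2-yl acetate F7, not isolated, and return to the route at aldehyde 25.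

**Further compounds**

F1 | step 8 | (2R)-1-(3,5-dimethoxyphenyl)tridecan-2-ol | CCCCCCCCCCC[C@@H](O)Cc1cc(OC)cc(OC)c1
F2 | step 8 | tert-butyl{[(2R)-1-(3,5-dimethoxyphenyl)tridecan-2-yl]oxy}dimethylsilane | CCCCCCCCCCC[C@H](Cc1cc(OC)cc(OC)c1)O[Si](C)(C)C(C)(C)C
F3 | step 8 | {[(2R)-1-(2-bromo-3,5-dimethoxyphenyl)tridecan-2-yl]oxy}(tert-butyl)dimethylsilane | CCCCCCCCCCC[C@H](Cc1cc(OC)cc(OC)c1Br)O[Si](C)(C)C(C)(C)C
F4 | step 8 | 2-{2-[(2R)-2-(tert-butyldimethylsilyloxy)tridecyl]-4,6-dimethoxyphenyl}-4,4,5,5-tetramethyl-1,3,2-dioxaborolane | CCCCCCCCCCC[C@H](Cc1cc(OC)cc(OC)c1B1OC(C)(C)C(C)(C)O1)O[Si](C)(C)C(C)(C)C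
F5 | step 12 | (2R)-1-(2-benzyloxy-6-bromo-3,5-dimethoxyphenyl)tridecan-2-yl acetate | CCCCCCCCCCC[C@H](Cc1c(Br)c(OC)cc(OC)c1OCc1ccccc1)OC(C)=O
F6 | step 12 | (2R)-1-(2-benzyloxy-6-ethenyl-3,5-dimethoxyphenyl)tridecan-2-yl acetate | CCCCCCCCCCC[C@H](Cc1c(C=C)c(OC)cc(OC)c1OCc1ccccc1)OC(C)=O
F7 | step 12 | (2R)-1-[2-benzyloxy-6-(1,2-dihydroxyethyl)-3,5-dimethoxyphenyl]tridecan-2-yl acetate (both epimers at the new carbinol carbon) | CCCCCCCCCCC[C@H](Cc1c(C(O)CO)c(OC)cc(OC)c1OCc1ccccc1)OC(C)=O
F8 | step 13 | (2R)-1-(2-benzyloxy-6-formyl-5-hydroxy-3-methoxyphenyl)tridecan-2-yl acetate | CCCCCCCCCCC[C@H](Cc1c(C=O)c(O)cc(OC)c1OCc1ccccc1)OC(C)=O
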